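**Retrosynthetic overview** (halimane numbering, C1–C20)

1. Late stage: the C15 acid comes from a silyl ether, C5=C6 from syn dehydration of a 5-OH, and the C18 acetate from Baeyer–Villiger oxidation of a C4 acetonyl group, itself made from a C4 allyl group by Wacker oxidation.
2. The route rests on the C5–C10 bond, which belongs to ring A and ring B alike and lies next to the quaternary C4. Cutting it transannularly (carbonyl-ene) opens both rings to a ten-membered ring C1–C10 with a C5 ketone.
3. That ring goes back by a Claisen shift (C4–C18) to an allyl enol ether, and by an oxy-Cope shift (C2–C3) to a ring B cyclohexane with O-allyl and isopropenyl on C5 and vinyl on C10.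
4. Ring B is made first (C8 from 4-methylcyclohexanone, C9 by conjugate addition of the C11–C15 chain, C10 by enolate vinylation, C5 by isopropenyl addition). It is then expanded to the ten-membered ring, and rings A and B are closed together.
5. Stereochemical plan: C4 is dictated by the C5 carbinol centre through the locked enol ether, so O-allyl and vinyl are placed cis to C11. C5 and C10 are re-formed after ring inversion under control of C8 and C9.

Key step: step 15

Assumption: lithium (R,R)-bis(1-phenylethyl)amide is taken to give the (S)-enol ether of 4-methylcyclohexanone, as it does with other 4-alkylcyclohexanones; if the sense were opposite, the (S,S)-amide would be used.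

**Step 1**
Reactants: 1 4-methylcyclohexanone
Product: 3 (S)-4-methyl-1-(trimethylsilyloxy)cyclohex-1-ene, via lithium enolate 2 (not isolated)
Conditions: lithium (R,R)-bis(1-phenylethyl)amide (from the amine and n-BuLi), LiCl, TMSCl (in situ), THF, −100 °C
Reagents that add atoms: chlorotrimethylsilane, C[Si](C)(C)Cl
Why: Enantioselective deprotonation of the prochiral ketone by a chiral lithium amide with internal silyl quench (desymmetrisation) should set C8, and material from the minor enantiomer is removed later as a diastereomer once the enantiopure side chain is attached.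

**Step 2**
Reactants: 3 (S)-4-methyl-1-(trimethylsilyloxy)cyclohex-1-ene
Product: 4 (S)-4-methylcyclohex-2-en-1-one
Conditions: Pd(OAc)2 (10 mol%), O2 (1 atm), DMSO, rt
Reagents that add atoms: none
Why: Saegusa–Ito oxidation, in which the divalent palladium enolate loses a β-hydride from C9 to give the C9=C10 enone without touching C8.

**Step 3**
Reactants: 4 (S)-4-methylcyclohex-2-en-1-one
Product: 5 (3R,4S)-3,4-dimethyl-1-(trimethylsilyloxy)cyclohex-1-ene
Conditions: MeMgBr, CuBr·SMe2 (5 mol%), TMSCl, HMPA, THF, −78 °C
Reagents that add atoms: methylmagnesium bromide, C[Mg]Br; chlorotrimethylsilane, C[Si](C)(C)Cl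
Why: Copper-catalysed conjugate addition with silyl trapping puts the C20 methyl on C9 anti to the C8 methyl (this centre is erased in step 4) and gives the enol ether regiospecifically.

**Step 4**
Reactants: 5 (3R,4S)-3,4-dimethyl-1-(trimethylsilyloxy)cyclohex-1-ene
Product: 6 (S)-3,4-dimethylcyclohex-2-en-1-one
Conditions: Pd(OAc)2 (10 mol%), O2 (1 atm), DMSO, rt
Reagents that add atoms: none
Why: A second Saegusa–Ito oxidation re-forms the C9=C10 double bond, now with the C20 methyl on C9.

**Step 5**
Reactants: 7 methyl hydrogen (R)-3-methylglutarate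
Product: 8 methyl (R)-5-hydroxy-3-methylpentanoate
Conditions: BH3·SMe2, THF, −10 °C → rt; MeOH
Reagents that add atoms: none
Why: Chemoselective borane reduction of the carboxylic acid in the presence of the methyl ester, so that the acid carbon becomes C11 and the ester carbon C15.

**Step 6**
Reactants: 8 methyl (R)-5-hydroxy-3-methylpentanoate
Product: 9 methyl (S)-5-bromo-3-methylpentanoate
Conditions: CBr4, PPh3, CH2Cl2, 0 °C
Reagents that add atoms: carbon tetrabromide, BrC(Br)(Br)Br
Why: Appel bromination of the primary alcohol (SN2 at C11, C13 untouched; the descriptor changes only by priority), run at once to forestall lactonisation.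

**Step 7**
Reactants: 9 methyl (S)-5-bromo-3-methylpentanoate
Product: 10 (S)-5-bromo-3-methylpentan-1-ol
Conditions: i-Bu2AlH, CH2Cl2, −78 → 0 °C; aq. potassium sodium tartrate
Reagents that add atoms: none
Why: Hydride reduction of the ester (C15) to the primary alcohol at low temperature, which leaves the primary bromide intact.

**Step 8**
Reactants: 10 (S)-5-bromo-3-methylpentan-1-ol
Product: 11 [(3S)-5-bromo-3-methylpentyl]oxy(tert-butyl)dimethylsilane
Conditions: TBSCl, imidazole, DMF, rt
Reagents that add atoms: tert-butyldimethylsilyl chloride, CC(C)(C)[Si](C)(C)Cl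
Why: Standard silylation of the C15 hydroxyl, giving a group that survives the organometallic and thermal steps.

**Step 9**
Reactants: 11 [(3S)-5-bromo-3-methylpentyl]oxy(tert-butyl)dimethylsilane; 6 (S)-3,4-dimethylcyclohex-2-en-1-one
Product: 13 (3R,4S)-3-[(3R)-5-(tert-butyldimethylsilyloxy)-3-methylpentyl]-3,4-dimethyl-1-(trimethylsilyloxy)cyclohex-1-ene, via side-chain Grignard reagent 12 (not isolated)
Conditions: Mg, THF, 40 °C; then 6, CuBr·SMe2 (10 mol%), TMSCl, HMPA, THF, −78 °C; Et3N
Reagents that add atoms: chlorotrimethylsilane, C[Si](C)(C)Cl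
Why: Copper-catalysed, TMSCl/HMPA-accelerated conjugate addition of the Grignard reagent to the β,β-disubstituted enone should occur anti to the C8 methyl, which sets the quaternary C9 (C11 trans to C17, C20 cis to C17), and the enolate is trapped as the C5=C10 silyl enol ether.

**Step 10**
Reactants: 14 benzeneselenenyl chloride; 15 ethyl vinyl ether
Product: 17 (phenylselanyl)acetaldehyde, via α-chloro ether 16 (not isolated)
Conditions: CH2Cl2, −78 °C; then H2O, NaHCO3, rt
Reagents that add atoms: water, O
Why: Electrophilic addition of the selenenyl chloride across the enol ether (selenium on the terminal carbon) and hydrolysis of the α-chloro ether give the aldehyde that serves as a vinyl cation equivalent.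

**Step 11**
Reactants: 13 (3R,4S)-3-[(3R)-5-(tert-butyldimethylsilyloxy)-3-methylpentyl]-3,4-dimethyl-1-(trimethylsilyloxy)cyclohex-1-ene; 17 (phenylselanyl)acetaldehyde
Product: 19 (2S,3R,4S)-3-[(3R)-5-(tert-butyldimethylsilyloxy)-3-methylpentyl]-2-[1-hydroxy-2-(phenylselanyl)ethyl]-3,4-dimethylcyclohexan-1-one (both carbinol epimers), via lithium enolate 18 (not isolated)
Conditions: MeLi, THF, 0 °C; then 17, −78 °C; AcOH
Reagents that add atoms: none
Why: Regiospecific enolate generation by MeLi cleavage of the silyl enol ether, then aldol addition, in which the aldehyde should approach C10 anti to the pseudoaxial C20 methyl of the half-chair with C17 equatorial, so that the new branch is cis to C11 (the carbinol epimers converge in step 12).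

**Step 12**
Reactants: 19 (2S,3R,4S)-3-[(3R)-5-(tert-butyldimethylsilyloxy)-3-methylpentyl]-2-[1-hydroxy-2-(phenylselanyl)ethyl]-3,4-dimethylcyclohexan-1-one
Product: 20 (2R,3R,4S)-3-[(3R)-5-(tert-butyldimethylsilyloxy)-3-methylpentyl]-2-ethenyl-3,4-dimethylcyclohexan-1-one
Conditions: MsCl, Et3N, CH2Cl2, −20 → 0 °C
Reagents that add atoms: none
Why: Reductive elimination of the β-hydroxy selenide (mesylation, selenium-assisted departure through a seleniranium ion, loss of the selenenyl group) gives the terminal vinyl group and completes the known two-step enolate vinylation, and the short, cold exposure to Et3N should leave C10 unchanged.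

**Step 13**
Reactants: 20 (2R,3R,4S)-3-[(3R)-5-(tert-butyldimethylsilyloxy)-3-methylpentyl]-2-ethenyl-3,4-dimethylcyclohexan-1-one; 21 isopropenylmagnesium bromide
Product: 22 (1S,2R,3R,4S)-3-[(3R)-5-(tert-butyldimethylsilyloxy)-3-methylpentyl]-2-ethenyl-3,4-dimethyl-1-(prop-1-en-2-yl)cyclohexan-1-ol
Conditions: CeCl3 (anhydrous), THF, −78 °C; aq. NH4Cl
Reagents that add atoms: none
Why: 1,2-Addition of the weakly basic organocerium reagent (no enolisation of the β,γ-unsaturated ketone) should come equatorially and anti to the C10 vinyl group on the chair that has vinyl equatorial and C11 axial (C11 blocks the other face), giving the alcohol with OH cis to vinyl and to C11 and the two alkenyl groups trans.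

**Step 14**
Reactants: 22 (1S,2R,3R,4S)-3-[(3R)-5-(tert-butyldimethylsilyloxy)-3-methylpentyl]-2-ethenyl-3,4-dimethyl-1-(prop-1-en-2-yl)cyclohexan-1-ol; 23 allyl bromide
Product: 25 (1S,2R,3R,4S)-1-(allyloxy)-3-[(3R)-5-(tert-butyldimethylsilyloxy)-3-methylpentyl]-2-ethenyl-3,4-dimethyl-1-(prop-1-en-2-yl)cyclohexane, via sodium alkoxide 24 (not isolated)
Conditions: NaH, THF–DMF, 0 °C; then 23, n-Bu4NI (cat.), 0 °C → rt
Reagents that add atoms: none
Why: Williamson O-allylation of the tertiary alkoxide, which as its sodium salt at 0 °C should be alkylated faster than it undergoes anionic oxy-Cope rearrangement.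

**Step 15**
Reactants: 25 (1S,2R,3R,4S)-1-(allyloxy)-3-[(3R)-5-(tert-butyldimethylsilyloxy)-3-methylpentyl]-2-ethenyl-3,4-dimethyl-1-(prop-1-en-2-yl)cyclohexane
Product: 28 18-vinyl-15-(tert-butyldimethylsilyloxy)halim-1-en-5-ol (4-allyl-5-hydroxyhalim-1-ene silyl ether; 5-OH anti to H10; H10 anti to C20; allyl syn to H10), via ten-membered allyl enol ether 26 (not isolated), via ten-membered ketone 27 (not isolated)
Conditions: PhMe, Et3N (trace), 210 °C, sealed tube or microwave, base-washed glass
Reagents that add atoms: none
Why: Thermal tandem oxy-Cope/Claisen/transannular carbonyl-ene reaction, the known cascade of 1,2-dialkenylcyclohexanol allyl ethers: a chair [3,3] shift through the ring B chair that holds isopropenyl and vinyl equatorial breaks C5–C10 and forms C2–C3, giving 26 with an E C1=C10 olefin and an enol ether in which O is cis to C3. The tetrasubstituted enol ether cannot rotate through the ten-membered ring, so the Claisen [3,3] shift can deliver the allyl group only to the face of C4 that points away from C10; C4 (C4–C18 bond) is thereby fixed by the carbinol centre C5 of 25, which is why its oxygen was placed cis to C11. Ketone 27 then undergoes the transannular carbonyl-ene reaction, C10 adding to the C5 carbonyl while the oxygen takes a hydrogen from C2 through a six-membered array, so that one transannular C5–C10 closure of the ten-membered ring produces both six-membered rings (ring A with the olefin moved to C1=C2, ring B re-formed). The ene step is expected to follow inversion of the ring (E olefin and carbonyl swing through the ring plane), as such ketones normally do, because only the inverted conformer gives a chair–chair array with C11 and C17 equatorial and C20 axial; this sets H10 anti to C20 and the 5-OH anti to H10 (trans ring fusion) and leaves the C18 allyl group axial and anti to the hydroxyl. The step needs E geometry at C1=C10 (secured by the trans-diequatorial alkenyl groups), one face for the Claisen shift (secured by the locked enol ether) and closure from the inverted conformer (secured by the C8 and C9 substituents), and acid must be excluded so that the enol ether survives until it rearranges.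

**Step 16**
Reactants: 28 18-vinyl-15-(tert-butyldimethylsilyloxy)halim-1-en-5-ol
Product: 29 18-acetyl-15-(tert-butyldimethylsilyloxy)halim-1-en-5-ol (C4 acetonyl compound)
Conditions: PdCl2 (10 mol%), CuCl, O2 (1 atm), DMF–H2O, rt
Reagents that add atoms: water, O
Why: Tsuji–Wacker oxidation is selective for the terminal olefin and gives the methyl ketone, the 5-OH being anti-periplanar to C18 and so unable to cyclise onto the olefin or the ketone, while the C1=C2 ring olefin is left.

**Step 17**
Reactants: 29 18-acetyl-15-(tert-butyldimethylsilyloxy)halim-1-en-5-ol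
Product: 30 18-acetyl-15-(tert-butyldimethylsilyloxy)halimane-5-ol
Conditions: H2 (1 atm), Pd/C, EtOAc, rt
Reagents that add atoms: none
Why: Heterogeneous hydrogenation of the only remaining olefin (C1=C2), needed before the peracid step, forms no stereocentre.

**Step 18**
Reactants: 30 18-acetyl-15-(tert-butyldimethylsilyloxy)halimane-5-ol
Product: 31 18-acetoxy-15-(tert-butyldimethylsilyloxy)halimane-5-ol
Conditions: (CF3CO)2O, H2O2·urea, Na2HPO4, CH2Cl2, 0 °C
Reagents that add atoms: trifluoroperacetic acid (made in the flask), OOC(=O)C(F)(F)F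
Why: Baeyer–Villiger oxidation in which the primary C18 carbon migrates in preference to methyl, giving the C18 acetate directly, while the buffer protects the silyl ether and the hindered tertiary alcohol is inert.

**Step 19**
Reactants: 31 18-acetoxy-15-(tert-butyldimethylsilyloxy)halimane-5-ol
Product: 32 18-acetoxy-15-(tert-butyldimethylsilyloxy)halim-5-ene
Conditions: MeO2CN–SO2NEt3 (Burgess reagent), PhMe, 70 °C
Reagents that add atoms: none
Why: Burgess dehydration is a syn elimination (Ei) of the sulfamate ester, and since C4 bears no hydrogen and H10 is anti to the axial 5-OH, only the cis hydrogen on C6 can be removed, giving C5=C6.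

**Step 20**
Reactants: 32 18-acetoxy-15-(tert-butyldimethylsilyloxy)halim-5-ene
Product: 33 18-acetoxyhalim-5-en-15-ol
Conditions: HF·pyridine, pyridine, THF, 0 °C → rt
Reagents that add atoms: none
Why: Fluoride cleavage of the primary silyl ether under buffered, non-basic conditions that spare the acetate and the trisubstituted olefin.

**Step 21**
Reactants: 33 18-acetoxyhalim-5-en-15-ol
Product: 34 18-acetoxyhalim-5-en-15-oic acid (target)
Conditions: TEMPO (cat.), PhI(OAc)2, MeCN–H2O, rt
Reagents that add atoms: water, O
Why: Nitroxyl-catalysed oxidation with a hypervalent iodine co-oxidant takes the primary alcohol through the aldehyde hydrate to the carboxylic acid without touching the olefin or the acetate.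

**Compound list**

1 | 4-methylcyclohexanone | CC1CCC(=O)CC1 | starting material
2 | lithium (S)-4-methylcyclohex-1-en-1-olate | [Li]OC1=CC[C@@H](C)CC1 | intermediate
3 | (S)-4-methyl-1-(trimethylsilyloxy)cyclohex-1-ene | C[Si](C)(C)OC1=CC[C@@H](C)CC1 | intermediate
4 | (S)-4-methylcyclohex-2-en-1-one | O=C1C=C[C@@H](C)CC1 | intermediate
5 | (3R,4S)-3,4-dimethyl-1-(trimethylsilyloxy)cyclohex-1-ene (trans) | C[Si](C)(C)OC1=C[C@H](C)[C@@H](C)CC1 | intermediate
6 | (S)-3,4-dimethylcyclohex-2-en-1-one | O=C1C=C(C)[C@@H](C)CC1 | intermediate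
7 | methyl hydrogen (R)-3-methylglutarate | OC(=O)C[C@@H](C)CC(=O)OC | starting material
8 | methyl (R)-5-hydroxy-3-methylpentanoate | OCC[C@@H](C)CC(=O)OC | intermediate
9 | methyl (S)-5-bromo-3-methylpentanoate | BrCC[C@@H](C)CC(=O)OC | intermediate
10 | (S)-5-bromo-3-methylpentan-1-ol | BrCC[C@@H](C)CCO | intermediate
11 | [(3S)-5-bromo-3-methylpentyl]oxy(tert-butyl)dimethylsilane | BrCC[C@@H](C)CCO[Si](C)(C)C(C)(C)C | intermediate
12 | [(3S)-5-(tert-butyldimethylsilyloxy)-3-methylpentyl]magnesium bromide | Br[Mg]CC[C@@H](C)CCO[Si](C)(C)C(C)(C)C | intermediate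
13 | (3R,4S)-3-[(3R)-5-(tert-butyldimethylsilyloxy)-3-methylpentyl]-3,4-dimethyl-1-(trimethylsilyloxy)cyclohex-1-ene (C5=C10 enol ether; C11 trans to C17) | C[Si](C)(C)OC1=C[C@](C)(CC[C@@H](C)CCO[Si](C)(C)C(C)(C)C)[C@@H](C)CC1 | intermediate
14 | benzeneselenenyl chloride | Cl[Se]c1ccccc1 | starting material
15 | ethyl vinyl ether | C=COCC | starting material
16 | 1-chloro-1-ethoxy-2-(phenylselanyl)ethane | CCOC(Cl)C[Se]c1ccccc1 | intermediate
17 | (phenylselanyl)acetaldehyde | O=CC[Se]c1ccccc1 | intermediate
18 | lithium enolate of the ring B ketone (C5=C10) | [Li]OC1=C[C@](C)(CC[C@@H](C)CCO[Si](C)(C)C(C)(C)C)[C@@H](C)CC1 | intermediate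
19 | (2S,3R,4S)-3-[(3R)-5-(tert-butyldimethylsilyloxy)-3-methylpentyl]-2-[1-hydroxy-2-(phenylselanyl)ethyl]-3,4-dimethylcyclohexan-1-one (C10 branch cis to C11; carbinol epimers) | O=C1CC[C@H](C)[C@@](C)(CC[C@@H](C)CCO[Si](C)(C)C(C)(C)C)[C@H]1C(O)C[Se]c1ccccc1 | intermediate
20 | (2R,3R,4S)-3-[(3R)-5-(tert-butyldimethylsilyloxy)-3-methylpentyl]-2-ethenyl-3,4-dimethylcyclohexan-1-one (vinyl cis to C11) | O=C1CC[C@H](C)[C@@](C)(CC[C@@H](C)CCO[Si](C)(C)C(C)(C)C)[C@H]1C=C | intermediate
21 | isopropenylmagnesium bromide | CC(=C)[Mg]Br | starting material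
22 | (1S,2R,3R,4S)-3-[(3R)-5-(tert-butyldimethylsilyloxy)-3-methylpentyl]-2-ethenyl-3,4-dimethyl-1-(prop-1-en-2-yl)cyclohexan-1-ol (OH and vinyl cis to C11; isopropenyl cis to C20) | O[C@@]1(C(C)=C)CC[C@H](C)[C@@](C)(CC[C@@H](C)CCO[Si](C)(C)C(C)(C)C)[C@H]1C=C | intermediate
23 | allyl bromide | C=CCBr | starting material
24 | sodium alkoxide of 22 | [Na]O[C@@]1(C(C)=C)CC[C@H](C)[C@@](C)(CC[C@@H](C)CCO[Si](C)(C)C(C)(C)C)[C@H]1C=C | intermediate
25 | (1S,2R,3R,4S)-1-(allyloxy)-3-[(3R)-5-(tert-butyldimethylsilyloxy)-3-methylpentyl]-2-ethenyl-3,4-dimethyl-1-(prop-1-en-2-yl)cyclohexane (key-step precursor) | C=CCO[C@@]1(C(C)=C)CC[C@H](C)[C@@](C)(CC[C@@H](C)CCO[Si](C)(C)C(C)(C)C)[C@H]1C=C | intermediate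
26 | 5-(allyloxy)-4,8,9-trimethyl-9-[(3R)-5-(tert-butyldimethylsilyloxy)-3-methylpentyl]cyclodeca-1(10),4-diene (halimane numbering; C1=C10 E; enol ether O cis to C3) | C=CCO/C1=C(/C)CC/C=C/[C@](C)(CC[C@@H](C)CCO[Si](C)(C)C(C)(C)C)[C@@H](C)CC1 | intermediate
27 | 4-allyl-4,8,9-trimethyl-9-[(3R)-5-(tert-butyldimethylsilyloxy)-3-methylpentyl]cyclodec-1(10)-en-5-one (halimane numbering; C1=C10 E; C4 as in the target) | C=CC[C@]1(C)CC/C=C/[C@](C)(CC[C@@H](C)CCO[Si](C)(C)C(C)(C)C)[C@@H](C)CCC1=O | intermediate
28 | 18-vinyl-15-(tert-butyldimethylsilyloxy)halim-1-en-5-ol (4-allyl-5-hydroxyhalim-1-ene silyl ether; trans ring fusion; 5-OH anti to H10; allyl syn to H10) | C=CC[C@]1(C)CC=C[C@@H]2[C@]1(O)CC[C@H](C)[C@@]2(C)CC[C@@H](C)CCO[Si](C)(C)C(C)(C)C | intermediate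
29 | 18-acetyl-15-(tert-butyldimethylsilyloxy)halim-1-en-5-ol | CC(=O)C[C@]1(C)CC=C[C@@H]2[C@]1(O)CC[C@H](C)[C@@]2(C)CC[C@@H](C)CCO[Si](C)(C)C(C)(C)C | intermediate
30 | 18-acetyl-15-(tert-butyldimethylsilyloxy)halimane-5-ol | CC(=O)C[C@]1(C)CCC[C@@H]2[C@]1(O)CC[C@H](C)[C@@]2(C)CC[C@@H](C)CCO[Si](C)(C)C(C)(C)C | intermediate
31 | 18-acetoxy-15-(tert-butyldimethylsilyloxy)halimane-5-ol | CC(=O)OC[C@]1(C)CCC[C@@H]2[C@]1(O)CC[C@H](C)[C@@]2(C)CC[C@@H](C)CCO[Si](C)(C)C(C)(C)C | intermediate
32 | 18-acetoxy-15-(tert-butyldimethylsilyloxy)halim-5-ene | CC(=O)OC[C@]1(C)CCC[C@@H]2C1=CC[C@H](C)[C@@]2(C)CC[C@@H](C)CCO[Si](C)(C)C(C)(C)C | intermediate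
33 | 18-acetoxyhalim-5-en-15-ol | CC(=O)OC[C@]1(C)CCC[C@@H]2C1=CC[C@H](C)[C@@]2(C)CC[C@@H](C)CCO | intermediate
34 | (4R,8S,9R,10S,13R)-18-acetoxyhalim-5-en-15-oic acid | CC(=O)OC[C@]1(C)CCC[C@@H]2C1=CC[C@H](C)[C@@]2(C)CC[C@@H](C)CC(=O)O | target

**Step count and risk**

Total step count: 21. Longest linear sequence: 16 steps (steps 1–4, 9, 11–21).

Steps most likely to fail:

Step 15. The ten-membered ketone may close before its ring has inverted, which would give the ring fusion epimeric at C5 and C10, or adventitious acid may hydrolyse the enol ether before the Claisen shift. The fallback sets out from carbinol 22 and separates the three events. KH and 18-crown-6 in THF (0 °C → rt) give the potassium alkoxide F1, which undergoes anionic oxy-Cope rearrangement to the potassium enolate of the ten-membered ring F2. Allyl bromide 23 is added to the same flask and alkylates C4 on its one open face to give ketone 27, which is isolated; any O-allylated material is enol ether 26, which converges on 27 on gentle heating. The ketone is left to equilibrate its ring conformers and is closed at low temperature with Me2AlCl in CH2Cl2 (Lewis acid-promoted transannular carbonyl-ene reaction), which returns to the route at 28.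

Step 13. The organocerium reagent may attack the face syn to the vinyl group, or the β,γ-unsaturated ketone may lose its C10 configuration by enolisation. The fallback sets out from aldol 19 and reverses the order of events. Isopropenylmagnesium bromide 21 with CeCl3 is added to the β-hydroxy ketone itself. The metal alkoxide of the side-chain carbinol chelates the C5 carbonyl, which holds the C10 branch equatorial and C11 axial, so only the face anti to both is open, and no epimerisable vinyl ketone is ever formed. This gives the diol with the intact hydroxy selenide F3. MsCl and Et3N then eliminate the β-hydroxy selenide (the tertiary alcohol is not mesylated), which returns to the route at 22.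

Step 19. The tertiary sulfamate ester may ionise, after which the C5 cation can lose H10 (tetrasubstituted C5=C10 olefin) or suffer a 1,2-shift from C4. The fallback sets out from 31 and replaces the sulfamate by an isolated derivative that eliminates only in a concerted way. NaH, CS2 and then MeI in THF at 0 °C give the S-methyl xanthate of the 5-hydroxyl F4. Warming in toluene (80–110 °C) brings about a Chugaev syn elimination, for which only the cis hydrogen on C6 is within reach, and this returns to the route at 32.

**Further compounds**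
F1 | step 15 | potassium alkoxide of carbinol 22 | [K]O[C@@]1(C(C)=C)CC[C@H](C)[C@@](C)(CC[C@@H](C)CCO[Si](C)(C)C(C)(C)C)[C@H]1C=C
F2 | step 15 | potassium enolate of the ten-membered ring (C4=C5 enolate with O cis to C3; C1=C10 E) | [K]O/C1=C(/C)CC/C=C/[C@](C)(CC[C@@H](C)CCO[Si](C)(C)C(C)(C)C)[C@@H](C)CC1
F3 | step 13 | (1S,2S,3R,4S)-3-[(3R)-5-(tert-butyldimethylsilyloxy)-3-methylpentyl]-2-[1-hydroxy-2-(phenylselanyl)ethyl]-3,4-dimethyl-1-(prop-1-en-2-yl)cyclohexan-1-ol (carbinol epimers) | O[C@@]1(C(C)=C)CC[C@H](C)[C@@](C)(CC[C@@H](C)CCO[Si](C)(C)C(C)(C)C)[C@H]1C(O)C[Se]c1ccccc1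
F4 | step 19 | O-[18-acetoxy-15-(tert-butyldimethylsilyloxy)halimane-5-yl] S-methyl dithiocarbonate | CC(=O)OC[C@]1(C)CCC[C@@H]2[C@]1(OC(=S)SC)CC[C@H](C)[C@@]2(C)CC[C@@H](C)CCO[Si](C)(C)C(C)(C)C
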